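**Retrosynthetic overview**

1. Rings: A (benzoic acid ring), B (hexasubstituted ring, numbered as the phthalide: C-1 lactone C=O, C-3 lactone CH2, C-4 ether O, C-5 ester O, C-6 CH2OH, C-7 OH, C-7a), C (seven-membered depsidone lactone), D (γ-lactone). Ring D is closed last, on the complete A–C–B skeleton, by forming the aryl–C(=O) bond C-7a–C-1 in a hydroxyl-directed C–H carbonylation in which CO supplies C-1.
2. Feature that permits this: in ring B, C-7a is the only ring carbon that still bears H. It lies ortho to the CH2OH arm on C-3a (directing group) and ortho to the C-7 oxygen (electron release). The other hydroxymethyl carbon (on C-6) sits between two oxygen-bearing carbons and has no ortho C–H.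
3. Ring C: ester C–O bond by lactonisation, after the diaryl ether C–O bond is made by SNAr of a ring B salicylaldehyde on a 2-fluoroisophthalate (ring A). The formyl group is a masked phenol (Baeyer–Villiger), so the ether and ester oxygens cannot be confused.
4. Ring B comes from the centrosymmetric bis-acetonide of 2,5-bis(hydroxymethyl)hydroquinone: its two equivalent C–H bonds become the C-5 oxygen (lithiation/formylation, later Baeyer–Villiger) and the lactone carbonyl site (key step). Ring A comes from 3-fluoro-5-methylphenol by two regioselective carboxylations.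
5. Order of ring formation: two temporary 1,3-dioxine rings (step 6), ring C (step 12), ring D (step 13).

Key step: step 13

Remark: the target has no stereocentre, so no stereocontrol is needed; 3-fluoro-5-methylphenol and diethyl 2,5-dihydroxyterephthalate are taken as the commercial starting materials.

**Route**

Step 1
Reactants: 1 3-fluoro-5-methylphenol
Product: 2 1-fluoro-3-(methoxymethoxy)-5-methylbenzene
Conditions: NaH, MOMCl, THF, 0 °C to rt
Reagents that add atoms: chloromethyl methyl ether, COCCl
Why: Williamson-type O-alkylation of the sodium phenoxide installs an acid-labile MOM ether that protects the future ring A hydroxyl and later cooperates with fluorine as an ortho-directing group.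

Step 2
Reactants: 2 1-fluoro-3-(methoxymethoxy)-5-methylbenzene
Product: 4 tert-butyl 2-fluoro-6-(methoxymethoxy)-4-methylbenzoate, via aryllithium 3 (not isolated)
Conditions: n-BuLi, THF, −78 °C; then Boc2O, −78 °C to rt; H2O
Reagents that add atoms: di-tert-butyl dicarbonate, CC(C)(C)OC(=O)OC(=O)OC(C)(C)C
Why: Directed ortho-metalation removes the most acidic ring proton, the one flanked by F and OMOM, and acyl substitution on Boc2O gives the tert-butyl ester, the low temperature preventing loss of LiF to an aryne.

Step 3
Reactants: 4 tert-butyl 2-fluoro-6-(methoxymethoxy)-4-methylbenzoate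
Product: 5 tert-butyl 3-bromo-2-fluoro-6-(methoxymethoxy)-4-methylbenzoate
Conditions: NBS, MeCN, 0 °C to rt
Reagents that add atoms: N-bromosuccinimide, O=C1CCC(=O)N1Br
Why: Electrophilic aromatic bromination should go para to the MOM-oxy group and meta to the ester, as in the 4-bromination of 3-fluoroanisole, which places bromine between F and CH3.

Step 4
Reactants: 5 tert-butyl 3-bromo-2-fluoro-6-(methoxymethoxy)-4-methylbenzoate
Product: 7 1-benzyl 3-tert-butyl 2-fluoro-4-(methoxymethoxy)-6-methylbenzene-1,3-dicarboxylate, via arylmagnesium chloride 6 (not isolated)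
Conditions: iPrMgCl·LiCl, THF, −20 °C; then CbzCl, −40 to 0 °C
Reagents that add atoms: benzyl chloroformate, O=C(Cl)OCc1ccccc1
Why: Bromine–magnesium exchange tolerates the tert-butyl ester and the ortho-fluorine below 0 °C, and acylation of the aryl Grignard reagent by the chloroformate gives a benzyl ester that is orthogonal to the tert-butyl ester and activates the C–F bond from the second ortho position.

Step 5
Reactants: 8 diethyl 2,5-dihydroxyterephthalate
Product: 9 2,5-bis(hydroxymethyl)benzene-1,4-diol
Conditions: LiAlH4 (excess), THF, 0 °C to reflux; H2O work-up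
Reagents that add atoms: none
Why: Hydride reduction of both salicylate-type esters (the phenoxides are spectators) should give the centrosymmetric bis(salicyl alcohol).

Step 6
Reactants: 9 2,5-bis(hydroxymethyl)benzene-1,4-diol
Product: 10 2,2,7,7-tetramethyl-4H,9H-benzo[1,2-d:4,5-d']bis[1,3]dioxine (bis-acetonide of 9)
Conditions: 2,2-dimethoxypropane, p-TsOH (cat.), acetone, rt
Reagents that add atoms: 2,2-dimethoxypropane, COC(C)(C)OC
Why: Acid-catalysed transketalisation ties each ortho-hydroxybenzyl alcohol unit into a six-membered 1,3-benzodioxine, which masks all four hydroxyl groups, keeps the two remaining ring C–H bonds equivalent and supplies ortho-directing ring oxygens.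

Step 7
Reactants: 10 bis-acetonide
Product: 12 2,2,7,7-tetramethyl-4H,9H-benzo[1,2-d:4,5-d']bis[1,3]dioxine-5-carbaldehyde, via aryllithium 11 (not isolated)
Conditions: n-BuLi, TMEDA, THF, −78 to 0 °C; then DMF, −78 °C to rt; H2O
Reagents that add atoms: N,N-dimethylformamide, CN(C)C=O
Why: Directed ortho-metalation between the aryl oxygen of one dioxine ring and the CH2O arm of the other (the two ring C–H bonds are equivalent, so one equivalent of base can give only one product) followed by formylation installs the carbon that is later exchanged for the ester oxygen of ring C.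

Step 8
Reactants: 12 bis-acetonide aldehyde
Product: 13 6-hydroxy-7-(hydroxymethyl)-2,2-dimethyl-4H-1,3-benzodioxine-5-carbaldehyde
Conditions: BCl3 (1.0 equiv), CH2Cl2, −78 °C; H2O
Reagents that add atoms: none
Why: Chelation-controlled Lewis acid cleavage, the known selective cleavage by BCl3 of an aryl ether oxygen ortho to a carbonyl group, should open only the dioxine ring whose aryl oxygen forms a six-membered chelate with the formyl oxygen, and the single equivalent of BCl3 is held in that chelate so that the second acetonide should remain.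

Step 9
Reactants: 13 ring B salicylaldehyde; 7 ring A fluoro diester
Product: 14 1-benzyl 3-tert-butyl 2-{[5-formyl-7-(hydroxymethyl)-2,2-dimethyl-4H-1,3-benzodioxin-6-yl]oxy}-4-(methoxymethoxy)-6-methylbenzene-1,3-dicarboxylate
Conditions: Cs2CO3, DMSO, 80 °C
Reagents that add atoms: none
Why: Nucleophilic aromatic substitution (addition–elimination) of fluoride, activated by the two ortho ester groups, by the phenoxide of 13 (its only acidic OH, made more acidic by the ortho formyl group) should give the fully ortho-substituted diaryl ether with the ether oxygen fixed at C-4 of ring B.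

Step 10
Reactants: 14 diaryl ether aldehyde
Product: 16 1-benzyl 3-tert-butyl 2-{[5-hydroxy-7-(hydroxymethyl)-2,2-dimethyl-4H-1,3-benzodioxin-6-yl]oxy}-4-(methoxymethoxy)-6-methylbenzene-1,3-dicarboxylate, via aryl formate 15 (not isolated)
Conditions: mCPBA, CH2Cl2, 0 °C to rt; then K2CO3 (cat.), MeOH, 0 °C
Reagents that add atoms: 3-chloroperoxybenzoic acid, O=C(OO)c1cccc(Cl)c1
Why: Baeyer–Villiger (Dakin-type) oxidation of the hindered ortho-aryloxy benzaldehyde should proceed with aryl migration to the formate, which mild methanolysis converts into the phenol that becomes the ester oxygen of ring C.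

Step 11
Reactants: 16 phenol benzyl ester
Product: 17 3-(tert-butoxycarbonyl)-2-{[5-hydroxy-7-(hydroxymethyl)-2,2-dimethyl-4H-1,3-benzodioxin-6-yl]oxy}-4-(methoxymethoxy)-6-methylbenzoic acid
Conditions: H2 (1 atm), Pd/C, EtOAc, rt
Reagents that add atoms: none
Why: Hydrogenolysis of the benzyl ester under neutral conditions frees the ring A carboxylic acid while the tert-butyl ester, MOM ether, acetonide and benzylic alcohol should stay intact.

Step 12
Reactants: 17 seco acid
Product: 18 depsidone alcohol (dibenzo[b,e][1,4]dioxepin-11-one; ring A carries CH3, OMOM and CO2tBu; ring B carries the fused 2,2-dimethyl-1,3-dioxine, one ring C–H and a free CH2OH ortho to the ether oxygen)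
Conditions: 2-chloro-1-methylpyridinium iodide, Et3N, CH2Cl2 (high dilution), reflux
Reagents that add atoms: none
Why: Mukaiyama lactonisation after carboxyl activation should close the seven-membered depsidone ring through the phenol (partly as phenoxide under Et3N), a closure expected to be faster than the eight-membered lactonisation by the un-ionised benzylic alcohol.

Step 13
Reactants: 18 depsidone alcohol
Product: 20 protected conneotricone (tert-butyl ester/MOM ether/acetonide of the target), via alkoxycarbonylpalladium acetate 19 (not isolated)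
Conditions: CO (1 atm), Pd(OAc)2 (10 mol%), N-acetylglycine (20 mol%), AgOAc (2.5 equiv), Li2CO3 (1 equiv), ClCH2CH2Cl, 90 °C
Reagents that add atoms: carbon monoxide, [C-]#[O+]
Why: Proposed new method: the primary alcohol of 18 binds Pd(OAc)2 and CO inserts into the Pd–O bond to give the alkoxycarbonylpalladium species 19, whose metal is held over the only C–H bond of ring B (C-7a, ortho to the CH2O arm and to the acetonide ring oxygen) and cleaves it by carboxylate-assisted concerted metalation–deprotonation to a six-membered acylpalladacycle; C–C reductive elimination then forms the aryl–C(=O) bond and closes the five-membered lactone, and zerovalent palladium is reoxidised to divalent palladium by AgOAc. The ring closes by contraction of the palladacycle with the arene C=C bond inside the new ring, a closure that a free acyl cation or radical would have to make in the unfavourable 5-endo mode. The closest known reaction types are the ligand-accelerated hydroxyl-directed C–H carbonylation of phenethyl alcohols to isochromanones (Pd(OAc)2, N-acyl amino acid, AgOAc, CO) and the thallation–carbonylation of benzylic alcohols to phthalides; new here is the direct catalytic use of a primary benzylic alcohol, which must carbonylate faster than it is dehydrogenated, and a CO-saturated metal without a free site for β-hydride elimination is expected to secure this. No stereocentre is formed. Site selectivity rests on the substrate: C-7a–H is the sole C–H of ring B, the other hydroxymethyl carbon is locked in the acetonide and has no ortho C–H, and the single C–H of ring A is flanked by two substituents with no hydroxyl group in reach. Li2CO3 buffers the acetic acid formed, so the acetonide, MOM ether, tert-butyl ester and depsidone ester should survive.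

Step 14
Reactants: 20 protected conneotricone
Product: 21 conneotricone
Conditions: TFA/CH2Cl2/H2O (10:10:1), 0 °C to rt
Reagents that add atoms: none
Why: Acidolysis should remove the three acid-labile groups in one operation (tert-butyl ester by loss of isobutene, MOM acetal and acetonide by hydrolysis), water intercepting benzylic cations, while the depsidone ester and the γ-lactone are stable to acid.

**Compound list**

1 | 3-fluoro-5-methylphenol | Cc1cc(O)cc(F)c1 | starting material
2 | 1-fluoro-3-(methoxymethoxy)-5-methylbenzene | COCOc1cc(C)cc(F)c1 | intermediate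
3 | 2-fluoro-6-(methoxymethoxy)-4-methylphenyllithium (not isolated) | COCOc1cc(C)cc(F)c1[Li] | intermediate
4 | tert-butyl 2-fluoro-6-(methoxymethoxy)-4-methylbenzoate | COCOc1cc(C)cc(F)c1C(=O)OC(C)(C)C | intermediate
5 | tert-butyl 3-bromo-2-fluoro-6-(methoxymethoxy)-4-methylbenzoate | COCOc1cc(C)c(Br)c(F)c1C(=O)OC(C)(C)C | intermediate
6 | [3-(tert-butoxycarbonyl)-2-fluoro-4-(methoxymethoxy)-6-methylphenyl]magnesium chloride (not isolated) | COCOc1cc(C)c([Mg]Cl)c(F)c1C(=O)OC(C)(C)C | intermediate
7 | 1-benzyl 3-tert-butyl 2-fluoro-4-(methoxymethoxy)-6-methylbenzene-1,3-dicarboxylate | COCOc1cc(C)c(C(=O)OCc2ccccc2)c(F)c1C(=O)OC(C)(C)C | intermediate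
8 | diethyl 2,5-dihydroxyterephthalate | CCOC(=O)c1cc(O)c(C(=O)OCC)cc1O | starting material
9 | 2,5-bis(hydroxymethyl)benzene-1,4-diol | OCc1cc(O)c(CO)cc1O | intermediate
10 | 2,2,7,7-tetramethyl-4H,9H-benzo[1,2-d:4,5-d']bis[1,3]dioxine | CC1(C)OCc2cc3OC(C)(C)OCc3cc2O1 | intermediate
11 | 5-lithio derivative of 10 (not isolated) | [Li]c1c2OC(C)(C)OCc2cc2OC(C)(C)OCc12 | intermediate
12 | 2,2,7,7-tetramethyl-4H,9H-benzo[1,2-d:4,5-d']bis[1,3]dioxine-5-carbaldehyde | O=Cc1c2OC(C)(C)OCc2cc2OC(C)(C)OCc12 | intermediate
13 | 6-hydroxy-7-(hydroxymethyl)-2,2-dimethyl-4H-1,3-benzodioxine-5-carbaldehyde | O=Cc1c(O)c(CO)cc2OC(C)(C)OCc12 | intermediate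
14 | 1-benzyl 3-tert-butyl 2-{[5-formyl-7-(hydroxymethyl)-2,2-dimethyl-4H-1,3-benzodioxin-6-yl]oxy}-4-(methoxymethoxy)-6-methylbenzene-1,3-dicarboxylate | Cc1cc(OCOC)c(C(=O)OC(C)(C)C)c(Oc2c(CO)cc3OC(C)(C)OCc3c2C=O)c1C(=O)OCc1ccccc1 | intermediate
15 | aryl formate of 16 (5-formyloxy compound, not isolated) | Cc1cc(OCOC)c(C(=O)OC(C)(C)C)c(Oc2c(CO)cc3OC(C)(C)OCc3c2OC=O)c1C(=O)OCc1ccccc1 | intermediate
16 | 1-benzyl 3-tert-butyl 2-{[5-hydroxy-7-(hydroxymethyl)-2,2-dimethyl-4H-1,3-benzodioxin-6-yl]oxy}-4-(methoxymethoxy)-6-methylbenzene-1,3-dicarboxylate | Cc1cc(OCOC)c(C(=O)OC(C)(C)C)c(Oc2c(CO)cc3OC(C)(C)OCc3c2O)c1C(=O)OCc1ccccc1 | intermediate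
17 | 3-(tert-butoxycarbonyl)-2-{[5-hydroxy-7-(hydroxymethyl)-2,2-dimethyl-4H-1,3-benzodioxin-6-yl]oxy}-4-(methoxymethoxy)-6-methylbenzoic acid | Cc1cc(OCOC)c(C(=O)OC(C)(C)C)c(Oc2c(CO)cc3OC(C)(C)OCc3c2O)c1C(=O)O | intermediate
18 | depsidone alcohol (ring C closed; CO2tBu, OMOM, acetonide, free CH2OH, one ring B C–H) | Cc1cc(OCOC)c(C(=O)OC(C)(C)C)c2c1C(=O)Oc1c3COC(C)(C)Oc3cc(CO)c1O2 | intermediate
19 | alkoxycarbonylpalladium acetate derived from 18 (not isolated) | Cc1cc(OCOC)c(C(=O)OC(C)(C)C)c2c1C(=O)Oc1c3COC(C)(C)Oc3cc(COC(=O)[Pd]OC(C)=O)c1O2 | intermediate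
20 | protected conneotricone (tert-butyl ester, MOM ether, acetonide) | Cc1cc(OCOC)c(C(=O)OC(C)(C)C)c2c1C(=O)Oc1c3COC(C)(C)Oc3c3C(=O)OCc3c1O2 | intermediate
21 | conneotricone | Cc1cc(O)c(C(=O)O)c2c1C(=O)Oc1c(CO)c(O)c3c(c1O2)COC3=O | target

**Step count and risks**

Total step count: 14. Longest linear sequence: 10 steps (steps 5–14 from 8; the ring A branch, steps 1–4 then 9–14, is equally long).

Steps most likely to fail:

1. Step 13 (Proposed new method). What may go wrong: dehydrogenation of the primary benzylic alcohol to the aldehyde by divalent palladium outrunning CO insertion, or slow C–H cleavage at the hindered position with gradual loss of the acetonide. Fallback with known chemistry, setting out from 16 and returning at 20: the free phenol of 16 is para to the only open position of ring B, so iodination with N-iodosuccinimide should give the iodophenol F1. Carbonylative lactonisation of this ortho-iodobenzyl alcohol under zerovalent palladium catalysis (Pd(PPh3)4, CO, Et3N, DMF, 70 °C) gives the phthalide F2. Hydrogenolysis of the benzyl ester (H2, Pd/C) gives the acid F3, and Mukaiyama lactonisation as in step 12 gives 20.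

2. Step 8. What may go wrong: loss of site selectivity between the two acetonides (cleavage of both, or of the one remote from the aldehyde), or chlorination of the freed benzylic alcohol. Fallback setting out from 12 and returning at 13: both acetonides are hydrolysed (aq. HCl, THF) to 2,5-dihydroxy-3,6-bis(hydroxymethyl)benzaldehyde F4. Mono-ketalisation (2,2-dimethoxypropane, 1.1 equiv, PPTS, acetone, 0 °C) should then protect only the salicyl alcohol unit remote from the aldehyde, because the phenol ortho to the formyl group is held in a hydrogen bond and is the poorer nucleophile; this gives 13.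

3. Step 12. What may go wrong: competing acylation of the free primary alcohol (eight-membered lactone or oligomers) in place of the phenol. Fallback setting out from 16 and returning at 18: selective silylation of the primary alcohol (TBSCl, imidazole, DMF, 0 °C) gives the silyl ether F5. Hydrogenolysis (H2, Pd/C) gives the acid F6 and Mukaiyama lactonisation, now with the phenol as the only nucleophile, gives the silylated depsidone F7. Desilylation (HF·pyridine, THF) gives 18.

Further compounds
F1 | step 13 | 1-benzyl 3-tert-butyl 2-{[5-hydroxy-7-(hydroxymethyl)-8-iodo-2,2-dimethyl-4H-1,3-benzodioxin-6-yl]oxy}-4-(methoxymethoxy)-6-methylbenzene-1,3-dicarboxylate | Cc1cc(OCOC)c(C(=O)OC(C)(C)C)c(Oc2c(CO)c(I)c3OC(C)(C)OCc3c2O)c1C(=O)OCc1ccccc1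
F2 | step 13 | phthalide phenol benzyl ester (γ-lactone closed, ring C open) | Cc1cc(OCOC)c(C(=O)OC(C)(C)C)c(Oc2c3COC(=O)c3c3OC(C)(C)OCc3c2O)c1C(=O)OCc1ccccc1
F3 | step 13 | phthalide phenol carboxylic acid (seco acid of 20) | Cc1cc(OCOC)c(C(=O)OC(C)(C)C)c(Oc2c3COC(=O)c3c3OC(C)(C)OCc3c2O)c1C(=O)O
F4 | step 8 | 2,5-dihydroxy-3,6-bis(hydroxymethyl)benzaldehyde | O=Cc1c(O)c(CO)cc(O)c1CO
F5 | step 12 | tert-butyldimethylsilyl ether of 16 (at the primary alcohol) | Cc1cc(OCOC)c(C(=O)OC(C)(C)C)c(Oc2c(CO[Si](C)(C)C(C)(C)C)cc3OC(C)(C)OCc3c2O)c1C(=O)OCc1ccccc1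
F6 | step 12 | tert-butyldimethylsilyl ether of 17 | Cc1cc(OCOC)c(C(=O)OC(C)(C)C)c(Oc2c(CO[Si](C)(C)C(C)(C)C)cc3OC(C)(C)OCc3c2O)c1C(=O)O
F7 | step 12 | tert-butyldimethylsilyl ether of 18 | Cc1cc(OCOC)c(C(=O)OC(C)(C)C)c2c1C(=O)Oc1c3COC(C)(C)Oc3cc(CO[Si](C)(C)C(C)(C)C)c1O2
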